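**Strategy.** The cyclohexane is opened at the C1–C2 bond (C1 carries the C(OH)(CH2OAc)2 group, C2 the hydroxyl), giving an acyclic aldehyde whose other end is a symmetric 2-alkylidenepropane-1,3-diol. Because the two CH2O arms on the side-chain carbinol carbon are equivalent, either hydroxyl can be ionised by palladium. Et3B turns the π-allyl into an allylborane that attacks the aldehyde through a chair transition state, closing the ring and setting C1 and C2 trans to each other and C2 trans to the equatorial C3 isopropenyl in one operation. The C3/C4 pair (C4 quaternary: methyl, vinyl) is set beforehand by an enantioselective Ireland–Claisen rearrangement of geranyl 3-methylbut-3-enoate.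

Key step: step 8

Assumption: the (R,R)-bromoborane is taken to deliver the (2S,3S) acid; should the facial sense be the opposite, the (S,S)-reagent is used with no other change.

Step 1
Reactants: 1 geraniol; 2 3-methylbut-3-enoic acid
Product: 3 geranyl 3-methylbut-3-enoate
Conditions: DCC, DMAP (5 mol %), CH2Cl2, 0 °C
Reagents that add atoms: none
Why: Steglich esterification of a primary allylic alcohol, with low temperature and little DMAP so that the β,γ-double bond of the acid should not move into conjugation.

Step 2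
Reactants: 3 geranyl 3-methylbut-3-enoate
Product: 6 (2S,3S)-3-ethenyl-3,7-dimethyl-2-(prop-1-en-2-yl)oct-6-enoic acid, via boron ketene acetal 4 (not isolated), via boron carboxylate 5 (not isolated)
Conditions: (4R,5R)-2-bromo-4,5-diphenyl-1,3-bis[3,5-bis(trifluoromethyl)phenylsulfonyl]-1,3,2-diazaborolidine (made from the (R,R)-bis-sulfonamide and BBr3, CH2Cl2, 25 °C), Et3N, toluene–hexane, −78 → 4 °C; then H2O
Reagents that add atoms: none
Why: Enantioselective boron-mediated Ireland–Claisen rearrangement: soft enolisation is expected to give the ketene acetal with isopropenyl trans to O–B, the (E)-allyl unit then rearranges through a chair (chain equatorial, methyl axial) that places isopropenyl and methyl in the required (2S,3S) relationship at the tertiary and quaternary carbons, and the C2-symmetric sulfonamide ligand on boron selects the face.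

Step 3
Reactants: 6 (2S,3S)-3-ethenyl-3,7-dimethyl-2-(prop-1-en-2-yl)oct-6-enoic acid
Product: 7 (2S,3S)-3-ethenyl-N-methoxy-N,3,7-trimethyl-2-(prop-1-en-2-yl)oct-6-enamide
Conditions: MeNH(OMe)·HCl, EDCI·HCl, HOBt, iPr2NEt, CH2Cl2, 0 → 25 °C
Reagents that add atoms: N,O-dimethylhydroxylamine hydrochloride, CNOC.Cl
Why: Carbodiimide/HOBt amide coupling under mild base should preserve the α-stereocentre and installs a Weinreb amide that can later be reduced only as far as the aldehyde.

Step 4
Reactants: 7 Weinreb amide
Product: 8 (2S,3S)-5-(3,3-dimethyloxiran-2-yl)-3-ethenyl-N-methoxy-N,3-dimethyl-2-(prop-1-en-2-yl)pentanamide (either epimer at the oxirane carbon)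
Conditions: mCPBA (1.05 equiv), NaHCO3, CH2Cl2, −10 °C
Reagents that add atoms: mCPBA, O=C(OO)c1cccc(Cl)c1
Why: Prilezhaev epoxidation should pick the electron-rich trisubstituted alkene over the hindered isopropenyl and the vinyl group on the quaternary carbon; the new oxirane stereocentre is irrelevant because it is cleaved in the next step.

Step 5
Reactants: 8 epoxide
Product: 9 (2S,3S)-3-ethenyl-N-methoxy-N,3-dimethyl-6-oxo-2-(prop-1-en-2-yl)hexanamide
Conditions: H5IO6, THF–Et2O, 0 °C
Reagents that add atoms: none
Why: Periodic acid opens the epoxide to the glycol and cleaves it (Malaprade-type cleavage) in one operation, releasing acetone and the chain-end aldehyde while the amide and the remaining alkenes stay inert.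

Step 6
Reactants: 9 aldehyde; 10 dimethyl malonate
Product: 11 dimethyl 2-[(4S,5S)-4-ethenyl-5-[methoxy(methyl)carbamoyl]-4,6-dimethylhept-6-en-1-ylidene]propanedioate
Conditions: piperidine (10 mol %), AcOH (10 mol %), 4 Å molecular sieves, CH2Cl2, 25 °C
Reagents that add atoms: none
Why: Knoevenagel condensation at the unhindered aldehyde gives an alkylidene malonate with no E/Z issue, because the two ester groups are identical.

Step 7
Reactants: 11 alkylidene malonate
Product: 12 (2S,3S)-3-ethenyl-8-hydroxy-7-(hydroxymethyl)-3-methyl-2-(prop-1-en-2-yl)oct-6-enal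
Conditions: iBu2AlH (7 equiv), CH2Cl2, −78 → −20 °C; aq. KNaC4H4O6
Reagents that add atoms: none
Why: iBu2AlH should reduce both conjugated esters 1,2 to the allylic diol while the Weinreb amide is held as its chelated aluminium hemiaminal and releases the aldehyde only on work-up; no stereocentre is touched.

Step 8
Reactants: 12 dihydroxy aldehyde
Product: 14 (1S,2S,3S,6S)-3-ethenyl-6-(3-hydroxyprop-1-en-2-yl)-3-methyl-2-(prop-1-en-2-yl)cyclohexan-1-ol, via allyl(diethyl)borane 13 (not isolated)
Conditions: Pd(OAc)2 (10 mol %), P(nBu)3 (20 mol %), Et3B (3 equiv), LiCl, Et3N, THF (0.01 M), 25 °C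
Reagents that add atoms: none
Why: Et3B activates one allylic hydroxyl for ionisation by zerovalent palladium (formed in situ from Pd(OAc)2 and the phosphine), and the π-allylpalladium exchanges allyl for ethyl with Et3B to give the nucleophilic allyl(diethyl)borane 13, which adds through its γ-carbon to the aldehyde in a closed six-membered Zimmerman–Traxler transition state. The closest known reactions are the palladium-catalysed, Et3B-promoted umpolung allylation of aldehydes with allylic alcohols (2-methylenepropane-1,3-diols included) and intramolecular allylboration. The cyclohexane closes in a 6-exo-trig mode at the carbonyl carbon, the allyl π-bond staying exocyclic, through a trans-decalin-like bicyclic array. Both new stereocentres (the side-chain-bearing carbon and the carbinol carbon) are controlled by the resident isopropenyl-bearing stereocentre: the chair places isopropenyl equatorial (quaternary methyl axial, vinyl equatorial), and the closed transition state then forces the oxygen and the allyl unit equatorial, i.e. trans,trans. The step needs γ- rather than α-attack, which the tether secures (α-attack would give an eight-membered ring), and it needs ionisation of either hydroxyl to lead to the same π-allyl, which the equivalence of the two CH2OH arms secures; a fast 1,3-boryl shift lets the allylborane reach the geometry with the chain trans to CH2B.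

Step 9
Reactants: 14 cyclised diol
Product: 15 (1R,2S,3S,6R)-3-ethenyl-6-[2-(hydroxymethyl)oxiran-2-yl]-3-methyl-2-(prop-1-en-2-yl)cyclohexan-1-ol (either epimer at the oxirane carbon)
Conditions: Ti(OiPr)4 (10 mol %), diethyl L-tartrate (12 mol %), tBuOOH (1.5 equiv), 4 Å molecular sieves, CH2Cl2, −20 °C
Reagents that add atoms: tert-butyl hydroperoxide, CC(C)(C)OO
Why: Katsuki–Sharpless epoxidation delivers oxygen only to the alkene of the allylic alcohol, so isopropenyl and vinyl (at best homoallylic to the ring hydroxyl) should stay untouched; the configuration of the new oxirane carbon is immaterial because it is erased in step 10.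

Step 10
Reactants: 15 epoxy diol
Product: 16 2-[(1R,2R,3S,4S)-4-ethenyl-2-hydroxy-4-methyl-3-(prop-1-en-2-yl)cyclohexyl]propane-1,2,3-triol
Conditions: HClO4 (5 mol %), THF–H2O (3:1), 0 → 25 °C
Reagents that add atoms: water, O
Why: Acid-catalysed hydrolysis of the 2,2-disubstituted epoxide gives the same triol whichever oxirane carbon water attacks, since the two arms become identical and the temporary stereocentre vanishes.

Step 11
Reactants: 16 tetraol
Product: 17 2-[(1R,2R,3S,4S)-4-ethenyl-2-hydroxy-4-methyl-3-(prop-1-en-2-yl)cyclohexyl]-2-hydroxypropane-1,3-diyl diacetate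
Conditions: Ac2O (2.2 equiv), pyridine, CH2Cl2, 0 °C
Reagents that add atoms: acetic anhydride, CC(=O)OC(C)=O
Why: Rate-selective acetylation should take only the two primary hydroxyls, because the ring hydroxyl is secondary and flanked by two branched equatorial substituents and the side-chain carbinol is tertiary.

**Compound list**

1 | geraniol, (2E)-3,7-dimethylocta-2,6-dien-1-ol | CC(C)=CCC/C(C)=C/CO | starting material
2 | 3-methylbut-3-enoic acid | CC(=C)CC(=O)O | starting material
3 | geranyl 3-methylbut-3-enoate | CC(=C)CC(=O)OC/C=C(\C)CCC=C(C)C | intermediate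
4 | boron ketene acetal of 3 on the (4R,5R)-diazaborolidine, isopropenyl trans to O–B and cis to the geranyloxy oxygen | CC(=C)/C=C(/OB1N([C@H](c2ccccc2)[C@H](N1S(=O)(=O)c1cc(cc(c1)C(F)(F)F)C(F)(F)F)c1ccccc1)S(=O)(=O)c1cc(cc(c1)C(F)(F)F)C(F)(F)F)OC/C=C(\C)CCC=C(C)C | intermediate (not isolated)
5 | boron carboxylate of acid 6 on the same (4R,5R)-diazaborolidine | C=C[C@](C)(CCC=C(C)C)[C@H](C(=C)C)C(=O)OB1N([C@H](c2ccccc2)[C@H](N1S(=O)(=O)c1cc(cc(c1)C(F)(F)F)C(F)(F)F)c1ccccc1)S(=O)(=O)c1cc(cc(c1)C(F)(F)F)C(F)(F)F | intermediate (not isolated)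
6 | (2S,3S)-3-ethenyl-3,7-dimethyl-2-(prop-1-en-2-yl)oct-6-enoic acid | C=C[C@](C)(CCC=C(C)C)[C@H](C(=C)C)C(=O)O | intermediate
7 | (2S,3S)-3-ethenyl-N-methoxy-N,3,7-trimethyl-2-(prop-1-en-2-yl)oct-6-enamide | C=C[C@](C)(CCC=C(C)C)[C@H](C(=C)C)C(=O)N(C)OC | intermediate
8 | (2S,3S)-5-(3,3-dimethyloxiran-2-yl)-3-ethenyl-N-methoxy-N,3-dimethyl-2-(prop-1-en-2-yl)pentanamide, epimers at the oxirane carbon | C=C[C@](C)(CCC1OC1(C)C)[C@H](C(=C)C)C(=O)N(C)OC | intermediate
9 | (2S,3S)-3-ethenyl-N-methoxy-N,3-dimethyl-6-oxo-2-(prop-1-en-2-yl)hexanamide | C=C[C@](C)(CCC=O)[C@H](C(=C)C)C(=O)N(C)OC | intermediate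
10 | dimethyl malonate | COC(=O)CC(=O)OC | starting material
11 | dimethyl 2-[(4S,5S)-4-ethenyl-5-[methoxy(methyl)carbamoyl]-4,6-dimethylhept-6-en-1-ylidene]propanedioate | C=C[C@](C)(CCC=C(C(=O)OC)C(=O)OC)[C@H](C(=C)C)C(=O)N(C)OC | intermediate
12 | (2S,3S)-3-ethenyl-8-hydroxy-7-(hydroxymethyl)-3-methyl-2-(prop-1-en-2-yl)oct-6-enal | C=C[C@](C)(CCC=C(CO)CO)[C@H](C(=C)C)C=O | intermediate
13 | (2S,3S)-7-[(diethylboranyl)methyl]-3-ethenyl-8-hydroxy-3-methyl-2-(prop-1-en-2-yl)oct-6-enal, chain trans to CH2B | C=C[C@](C)(CC/C=C(\CO)CB(CC)CC)[C@H](C(=C)C)C=O | intermediate (not isolated)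
14 | (1S,2S,3S,6S)-3-ethenyl-6-(3-hydroxyprop-1-en-2-yl)-3-methyl-2-(prop-1-en-2-yl)cyclohexan-1-ol | C=C[C@]1(C)CC[C@@H](C(=C)CO)[C@H](O)[C@H]1C(=C)C | intermediate
15 | (1R,2S,3S,6R)-3-ethenyl-6-[2-(hydroxymethyl)oxiran-2-yl]-3-methyl-2-(prop-1-en-2-yl)cyclohexan-1-ol, epimers at the oxirane carbon | C=C[C@]1(C)CC[C@@H](C2(CO)CO2)[C@H](O)[C@H]1C(=C)C | intermediate
16 | 2-[(1R,2R,3S,4S)-4-ethenyl-2-hydroxy-4-methyl-3-(prop-1-en-2-yl)cyclohexyl]propane-1,2,3-triol | C=C[C@]1(C)CC[C@@H](C(O)(CO)CO)[C@H](O)[C@H]1C(=C)C | intermediate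
17 | 2-[(1R,2R,3S,4S)-4-ethenyl-2-hydroxy-4-methyl-3-(prop-1-en-2-yl)cyclohexyl]-2-hydroxypropane-1,3-diyl diacetate | C=C[C@]1(C)CC[C@@H](C(O)(COC(C)=O)COC(C)=O)[C@H](O)[C@H]1C(=C)C | target

**Step count.** Total: 11 steps. Longest linear sequence: 11 steps (from geraniol).

**Steps most likely to fail**

1. Step 8. The π-allylpalladium may lose a β-hydrogen to give a diene, the allylborane may react between molecules, the amine may epimerise or conjugate the α-branched β,γ-unsaturated aldehyde, or closure may go through the cis chair. The fallback closes the same bond by a type 1 carbonyl-ene reaction. It sets out from aldehyde 9: Z-selective Horner–Wadsworth–Emmons olefination of the Ando type with ethyl 2-(diphenoxyphosphoryl)propanoate (NaH, THF, −78 °C) should give ethyl (2Z,6S,7S)-6-ethenyl-7-[methoxy(methyl)carbamoyl]-2,6,8-trimethylnona-2,8-dienoate F1. iBu2AlH then reduces ester and Weinreb amide to (2S,3S,6Z)-3-ethenyl-8-hydroxy-3,7-dimethyl-2-(prop-1-en-2-yl)oct-6-enal F2. Me2AlCl (2.2 equiv, CH2Cl2, −78 °C) should induce the ene closure through the same all-equatorial chair, the hydrogen being taken from the methyl group syn to the vinylic hydrogen, and the route is rejoined at diol 14.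

2. Step 2. Soft enolisation may give the other ketene acetal geometry (hence the other diastereomer), facial discrimination by the boron ligand may be poor, or the rearrangement may be too slow at low temperature. The fallback sets out from ester 3 and uses a classical Ireland–Claisen rearrangement followed by resolution. LiN(iPr)2 and Me3SiCl (THF, −78 → 25 °C) should give the trimethylsilyl ketene acetal F3 (isopropenyl trans to OSi), which rearranges on warming to the racemic trimethylsilyl ester F4. Aqueous work-up gives the racemic acid F5. Crystallisation of the 1-phenylethylammonium salt F6 (from the enantiomer of the amine whose salt with the (2S,3S) acid proves less soluble) and acidification return the route to acid 6.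

3. Step 7. Hydride may add 1,4 to the alkylidene malonate, the amide may be reduced past the aldehyde, or the esters may be reduced incompletely. The fallback builds the same symmetric diol from a simple enoate. It sets out from aldehyde 9: Morita–Baylis–Hillman reaction with methyl acrylate (DABCO) gives methyl (6S,7S)-6-ethenyl-3-hydroxy-7-[methoxy(methyl)carbamoyl]-6,8-dimethyl-2-methylidenenon-8-enoate F7. Acetylation (Ac2O, DMAP) gives its secondary acetate F8. DABCO-catalysed SN2'–SN2' transposition (THF, reflux) should move the acetate to the primary position, giving methyl (2E,6S,7S)-2-(acetoxymethyl)-6-ethenyl-7-[methoxy(methyl)carbamoyl]-6,8-dimethylnona-2,8-dienoate F9. iBu2AlH reduces ester, acetate and Weinreb amide, and the route is rejoined at dihydroxy aldehyde 12.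

**Further compounds**

F1 | step 8 | ethyl (2Z,6S,7S)-6-ethenyl-7-[methoxy(methyl)carbamoyl]-2,6,8-trimethylnona-2,8-dienoate | C=C[C@](C)(CC/C=C(/C)C(=O)OCC)[C@H](C(=C)C)C(=O)N(C)OC
F2 | step 8 | (2S,3S,6Z)-3-ethenyl-8-hydroxy-3,7-dimethyl-2-(prop-1-en-2-yl)oct-6-enal | C=C[C@](C)(CC/C=C(/C)CO)[C@H](C(=C)C)C=O
F3 | step 2 | {[(1E)-1-(geranyloxy)-3-methylbuta-1,3-dien-1-yl]oxy}trimethylsilane | CC(=C)/C=C(/O[Si](C)(C)C)OC/C=C(\C)CCC=C(C)C
F4 | step 2 | racemic trimethylsilyl (2S,3S)/(2R,3R)-3-ethenyl-3,7-dimethyl-2-(prop-1-en-2-yl)oct-6-enoate | C=C[C@](C)(CCC=C(C)C)[C@H](C(=C)C)C(=O)O[Si](C)(C)C.C=C[C@@](C)(CCC=C(C)C)[C@@H](C(=C)C)C(=O)O[Si](C)(C)C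
F5 | step 2 | racemic (2S,3S)/(2R,3R)-3-ethenyl-3,7-dimethyl-2-(prop-1-en-2-yl)oct-6-enoic acid | C=C[C@](C)(CCC=C(C)C)[C@H](C(=C)C)C(=O)O.C=C[C@@](C)(CCC=C(C)C)[C@@H](C(=C)C)C(=O)O
F6 | step 2 | 1-phenylethylammonium (2S,3S)-3-ethenyl-3,7-dimethyl-2-(prop-1-en-2-yl)oct-6-enoate, configuration of the single amine enantiomer not encoded in the SMILES | C=C[C@](C)(CCC=C(C)C)[C@H](C(=C)C)C(=O)[O-].CC([NH3+])c1ccccc1
F7 | step 7 | methyl (6S,7S)-6-ethenyl-3-hydroxy-7-[methoxy(methyl)carbamoyl]-6,8-dimethyl-2-methylidenenon-8-enoate, epimers at C3 | C=C[C@](C)(CCC(O)C(=C)C(=O)OC)[C@H](C(=C)C)C(=O)N(C)OC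
F8 | step 7 | methyl (6S,7S)-3-acetoxy-6-ethenyl-7-[methoxy(methyl)carbamoyl]-6,8-dimethyl-2-methylidenenon-8-enoate, epimers at C3 | C=C[C@](C)(CCC(OC(C)=O)C(=C)C(=O)OC)[C@H](C(=C)C)C(=O)N(C)OC
F9 | step 7 | methyl (2E,6S,7S)-2-(acetoxymethyl)-6-ethenyl-7-[methoxy(methyl)carbamoyl]-6,8-dimethylnona-2,8-dienoate | C=C[C@](C)(CC/C=C(\COC(C)=O)C(=O)OC)[C@H](C(=C)C)C(=O)N(C)OC
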